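**Retrosynthetic overview**

- The only ring is the 33-membered lactone (ring O, C1(=O), C2–C32). Its ester group divides the 32 ring carbons into two C16 halves, acyl C1–C16 and alkoxy C17–C32, so the C16–C17 bond lies opposite the ester and both halves are the same ω-functionalised C16 chain.
- Target 10 ⇐ 9 by saturation of the C15≡C16–C17≡C18 diyne; 9 ⇐ 8 by intramolecular oxidative sp–sp coupling at C16–C17, which forms the single ring.
- 8 ⇐ acid 7 + alcohol 6 by esterification; 7 ⇐ 6 by oxidation.
- 6 ⇐ 4 by moving the triple bond to the chain end; 4 ⇐ propargyl alcohol 1 + 1-bromotridecane 2.

Key step: step 5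

Remark: the target has no stereocentre and no double bond, so no stereochemical issue arises. The locants C1–C32 count the ring carbons from the lactone carbonyl (C1) round to the OCH2 carbon (C32).

**Route**

Step 1
Reactants: 1 prop-2-yn-1-ol (propargyl alcohol); 2 1-bromotridecane
Product: 4 hexadec-2-yn-1-ol, via lithium 3-lithioprop-2-yn-1-olate 3 (not isolated)
Conditions: n-BuLi (2.1 equiv), THF/HMPA (4:1), −78 → −20 °C; then 2, −20 °C → rt, 16 h; H2O
Reagents that add atoms: none
Why: C-alkylation of the propargyl alcohol dianion (acetylide SN2), in which the sp carbanion of 3 is far more nucleophilic than its alkoxide, so the primary bromide should be displaced at carbon in the dipolar medium without O-protection, and no stereocentre is formed.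

Step 2
Reactants: 4 hexadec-2-yn-1-ol
Product: 6 hexadec-15-yn-1-ol, via potassium 16-potassiohexadec-15-yn-1-olate 5 (not isolated)
Conditions: KH (4.5 equiv), H2N(CH2)3NH2, rt, 1 h (forms KNH(CH2)3NH2, KAPA); then 4 in THF, 0 °C → rt, 3 h; H2O, 0 °C
Reagents that add atoms: none
Why: Alkyne zipper reaction, in which KAPA walks the triple bond along the chain by reversible propargyl/allenyl deprotonation and reprotonation, the alkoxide end closes off one direction, and irreversible formation of the terminal acetylide 5 drains the equilibrium to the chain end before the water quench releases the alkynol.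

Step 3
Reactants: 6 hexadec-15-yn-1-ol (about half of the batch)
Product: 7 hexadec-15-ynoic acid
Conditions: CrO3, H2SO4, H2O, acetone, 0 °C → rt
Reagents that add atoms: water, O
Why: Jones oxidation, which takes the primary alcohol through the aldehyde and its hydrate to the carboxylic acid while the terminal alkyne is inert to hexavalent chromium in cold aqueous acetone.

Step 4
Reactants: 7 hexadec-15-ynoic acid; 6 hexadec-15-yn-1-ol
Product: 8 hexadec-15-yn-1-yl hexadec-15-ynoate
Conditions: DCC (1.1 equiv), DMAP (0.1 equiv), CH2Cl2, 0 °C → rt
Reagents that add atoms: none
Why: Steglich esterification, in which DCC activates the acid as its O-acylisourea and DMAP relays the acyl group to the unhindered primary alcohol under neutral conditions that leave both terminal alkynes untouched.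

Step 5
Reactants: 8 hexadec-15-yn-1-yl hexadec-15-ynoate
Product: 9 oxacyclotritriaconta-16,18-diyn-2-one
Conditions: Cu(OAc)2 (10 equiv), pyridine/Et2O (6:1), 45 °C; 8 in pyridine/Et2O added by syringe pump over 36 h (final about 1 mM), then 4 h
Reagents that add atoms: none
Why: Eglinton coupling used as a macrocyclisation: acetate and pyridine deprotonate the two copper-complexed terminal alkynes of 8 to copper acetylides, which are oxidised by divalent copper and joined within an acetate-bridged dinuclear copper acetylide, forming the C16–C17 sp–sp bond and releasing two equivalents of monovalent copper acetate. The closest known reaction type is this same reaction, the high-dilution oxidative cyclisation of α,ω-diynes with Cu(OAc)2 in pyridine, which is established for large rings and tolerates ester tethers. The single ring closes end to end by joining the two chain termini, and the 33-membered ring is large enough to hold the six collinear carbons C14–C15≡C16–C17≡C18–C19 without strain. No stereocentre is formed. The selectivity needed is ring closure over linear or cyclic oligomerisation; nothing in the flexible chain preorganises it, so it rests on a very low stationary concentration of 8, secured by slow addition into a large excess of Cu(OAc)2. Chemoselectivity is not in question because the two alkyne C–H bonds are the only reactive sites of 8 and react alike.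

Step 6
Reactants: 9 oxacyclotritriaconta-16,18-diyn-2-one
Product: 10 oxacyclotritriacontan-2-one (dotriacontan-32-olide)
Conditions: 9 first filtered through silica (removes Cu salts and pyridine); H2 (balloon), 10% Pd/C, EtOAc/THF, rt
Reagents that add atoms: none
Why: Heterogeneous catalytic hydrogenation, in which the conjugated diyne should take up four equivalents of H2 to become the saturated C15–C18 segment while the lactone C–O bond, remote from the unsaturation, is not hydrogenolysed.

**Compound list**

1 | prop-2-yn-1-ol (propargyl alcohol) | C#CCO | starting material
2 | 1-bromotridecane | CCCCCCCCCCCCCBr | starting material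
3 | lithium 3-lithioprop-2-yn-1-olate | [Li]C#CCO[Li] | intermediate
4 | hexadec-2-yn-1-ol | CCCCCCCCCCCCCC#CCO | intermediate
5 | potassium 16-potassiohexadec-15-yn-1-olate | [K]C#CCCCCCCCCCCCCCCO[K] | intermediate
6 | hexadec-15-yn-1-ol | C#CCCCCCCCCCCCCCCO | intermediate
7 | hexadec-15-ynoic acid | C#CCCCCCCCCCCCCCC(=O)O | intermediate
8 | hexadec-15-yn-1-yl hexadec-15-ynoate | C#CCCCCCCCCCCCCCC(=O)OCCCCCCCCCCCCCCC#C | intermediate
9 | oxacyclotritriaconta-16,18-diyn-2-one | O=C1CCCCCCCCCCCCCC#CC#CCCCCCCCCCCCCCCO1 | intermediate
10 | oxacyclotritriacontan-2-one (dotriacontan-32-olide) | O=C1CCCCCCCCCCCCCCCCCCCCCCCCCCCCCCCO1 | target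

**Step count and risks**

Total step count: 6. Longest linear sequence: 6 steps (1 → 4 → 6 → 7 → 8 → 9 → 10; the alcohol 6 is used twice, once as such and once after oxidation to 7).

Steps most likely to fail:

1. Step 5. Intermolecular coupling may outrun ring closure if 8 accumulates faster than the copper turns it over, giving linear oligomers and the cyclic dimer in place of the monomeric ring. The fallback sets out from 6 (with 7 as partner, before the ester 8 is made) and comes back at 9. The alkyne terminus of 6 would be brominated (NBS, AgNO3 cat., acetone) to 16-bromohexadec-15-yn-1-ol F1. Cadiot–Chodkiewicz cross-coupling of F1 with the free acid 7 (CuCl cat., NH2OH·HCl, EtNH2, MeOH/H2O, then acidification) should form the same C16–C17 bond intermolecularly and give 32-hydroxydotriaconta-15,17-diynoic acid F2. Yamaguchi macrolactonisation of F2 (2,4,6-trichlorobenzoyl chloride, Et3N, THF; then slow addition to DMAP in toluene, 90 °C) would close the ring at the ester C–O bond and deliver 9, which enters step 6 unchanged.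

2. Step 2. Migration over thirteen positions may stop short or be quenched by adventitious moisture, leaving internal alkyne and allene isomers that cannot be separated from 6. The fallback gives up the isomerisation and builds the terminal alkyne by one-carbon homologation. It uses no numbered compound of the route (4 is abandoned); it sets out from commercial pentadecan-15-olide F3 and comes back at 6. Half-reduction of F3 (i-Bu2AlH, 1.05 equiv, CH2Cl2, −78 °C) should give 15-hydroxypentadecanal F4. Ohira–Bestmann alkynylation of F4 (dimethyl (1-diazo-2-oxopropyl)phosphonate, K2CO3, MeOH, rt) should then give 6.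

3. Step 1. Displacement on the long-chain bromide by the poorly soluble dianion may be slow, with competing O-alkylation and E2 elimination of 2. The fallback sets out from 2 and comes back at 4. Alkylation of LiC≡CH·H2N(CH2)2NH2 with 2 in DMSO at rt should give pentadec-1-yne F5. Deprotonation of F5 (n-BuLi, THF, −78 °C) and hydroxymethylation with paraformaldehyde (−78 °C → rt) should then give 4, so no unprotected alkoxide is present during the C–C bond-forming SN2 step.

**Further compounds**

F1 | step 5 | 16-bromohexadec-15-yn-1-ol | BrC#CCCCCCCCCCCCCCCO
F2 | step 5 | 32-hydroxydotriaconta-15,17-diynoic acid | OCCCCCCCCCCCCCCC#CC#CCCCCCCCCCCCCCC(=O)O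
F3 | step 2 | pentadecan-15-olide (oxacyclohexadecan-2-one) | O=C1CCCCCCCCCCCCCCO1
F4 | step 2 | 15-hydroxypentadecanal | O=CCCCCCCCCCCCCCCO
F5 | step 1 | pentadec-1-yne | C#CCCCCCCCCCCCCC
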